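**Retrosynthetic overview**
- Last step: one Lindlar semi-hydrogenation of a 5,6;14,15-diyne sets both Z-alkenes.
- C7–C8: anti-aldol of a 10-chloro-12-siloxy-cyclopentenone enolate with a C1–C7 ynal ester, acetylated in the same flask; C12 controls C8, the closed transition state controls C7.
- C10–Cl by enone α-chlorination; the C9 ketone by oxidation of the original carbinol carbon, so the original carbonyl carbon becomes the C12 carbinol (chirality relay).
- Key step, C12–C13: Ti(III)-mediated radical Barbier-type propargylation of a commercial (R)-4-hydroxycyclopentenone, anti to the C9 oxygen; then acetylide alkylation (C15–C16).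
- No ring is formed: the single carbocycle comes from the chiral-pool cyclopentenone.

Assumption: positions use prostanoid numbering (C1 ester carbon, C7 acetoxy carbon, C8–C12 ring, C13–C20 lower chain); 1, 2, 7 and 14 are taken as commercial.

**Step 1**
Reactants: 1 (R)-4-hydroxycyclopent-2-en-1-one; 2 3-bromoprop-1-yne
Product: 6 (1S,4R)-1-(prop-2-yn-1-yl)-1,4-bis[(trimethylsilyl)oxy]cyclopent-2-ene, via silylated enone 3 (not isolated), via allenyltitanocene chloride 4 (not isolated), via titanocene alkoxide 5 (not isolated)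
Conditions: TMSCl (5 equiv), 2,4,6-collidine (7 equiv), THF, 20 °C, 30 min; then Cp2TiCl2 (0.2 equiv), Mn dust (8 equiv), 2 (2.5 equiv, slow addition), THF, 20 °C; filtration, non-aqueous work-up
Reagents that add atoms: chlorotrimethylsilane, C[Si](C)(C)Cl
Why: Ti(III)-mediated radical Barbier-type propargylation (Nugent–RajanBabu reagent, catalytic in Ti): Cp2TiCl abstracts bromine from 2 to give the propargyl radical, a second Ti(III) captures it as 4, and 4 transfers the propargyl group 1,2 (SE2′) to the carbonyl of 3 on the face anti to the C9 siloxy group, which sets C12, while TMSCl silylates alkoxide 5 and turns the catalyst over.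

**Step 2**
Reactants: 6 (1S,4R)-1-(prop-2-yn-1-yl)-1,4-bis[(trimethylsilyl)oxy]cyclopent-2-ene; 7 1-iodopentane
Product: 10 (1R,4S)-4-(oct-2-yn-1-yl)-4-[(trimethylsilyl)oxy]cyclopent-2-en-1-ol, via lithium acetylide 8 (not isolated), via octynyl bis-silyl ether 9 (not isolated)
Conditions: n-BuLi (1.1 equiv), THF, −78 °C; DMPU, 7 (1.5 equiv), −78 → 20 °C; then K2CO3 (0.1 equiv), MeOH, 0 °C, 15 min
Reagents that add atoms: none
Why: Acetylide alkylation (SN2) with the primary iodide, then selective methanolysis of the less hindered secondary allylic TMS ether while the tertiary one reacts much more slowly; no stereocentre is touched and the minor C12 epimer from step 1 is removed here by chromatography.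

**Step 3**
Reactants: 10 (1R,4S)-4-(oct-2-yn-1-yl)-4-[(trimethylsilyl)oxy]cyclopent-2-en-1-ol
Product: 11 (S)-4-(oct-2-yn-1-yl)-4-[(trimethylsilyl)oxy]cyclopent-2-en-1-one
Conditions: MnO2 (15 equiv), CH2Cl2, 20 °C
Reagents that add atoms: none
Why: MnO2 oxidation of the secondary allylic alcohol gives the C9 enone, so the stereocentre of 1 is spent after it has set C12, which stays untouched.

**Step 4**
Reactants: 11 (S)-4-(oct-2-yn-1-yl)-4-[(trimethylsilyl)oxy]cyclopent-2-en-1-one
Product: 13 (S)-2-chloro-4-(oct-2-yn-1-yl)-4-[(trimethylsilyl)oxy]cyclopent-2-en-1-one, via trans-dichloride 12 (not isolated)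
Conditions: PhICl2 (1.15 equiv), pyridine (3 equiv), CH2Cl2, 0 → 20 °C
Reagents that add atoms: (dichloroiodo)benzene, ClI(Cl)c1ccccc1
Why: Enone α-chlorination by chlorine addition and pyridine-promoted dehydrochlorination of 12 through its acidic C10–H, which puts chlorine on C10 and should favour the conjugated alkene over the isolated alkyne under pyridine-buffered conditions.

**Step 5**
Reactants: 14 hex-5-ynoic acid
Product: 16 7-oxohept-5-ynoic acid, via dilithio salt 15 (not isolated)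
Conditions: n-BuLi (2.1 equiv), THF, −78 → −20 °C; DMF (3 equiv), −78 → 0 °C; inverse quench into cold 1 M HCl
Reagents that add atoms: N,N-dimethylformamide, CN(C)C=O
Why: Bouveault-type formylation of the acetylide carbon of the carboxylate/acetylide dianion by DMF, with the aldehyde released on acidic inverse quench.

**Step 6**
Reactants: 16 7-oxohept-5-ynoic acid
Product: 17 methyl 7-oxohept-5-ynoate
Conditions: MeI (1.5 equiv), KHCO3 (1.5 equiv), DMF, 20 °C
Reagents that add atoms: iodomethane, CI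
Why: SN2 O-methylation of the carboxylate under weak base esterifies the acid without touching the base-sensitive ynal.

**Step 7**
Reactants: 13 (S)-2-chloro-4-(oct-2-yn-1-yl)-4-[(trimethylsilyl)oxy]cyclopent-2-en-1-one; 17 methyl 7-oxohept-5-ynoate
Product: 21 methyl (7R)-7-acetoxy-7-[(1R,5S)-3-chloro-5-hydroxy-5-(oct-2-yn-1-yl)-2-oxocyclopent-3-en-1-yl]hept-5-ynoate, via lithium dienolate 18 (not isolated), via lithium aldolate 19 (not isolated), via silyl-protected acetate 20 (not isolated)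
Conditions: LDA (1.05 equiv), THF, −78 °C; 17 (1.2 equiv), −78 °C, 20 min; Ac2O (2 equiv), −78 → −40 °C; then AcOH/MeOH/H2O, 20 °C
Reagents that add atoms: acetic anhydride, CC(=O)OC(C)=O
Why: Kinetic lithium aldol of the cyclic (E)-enolate 18 through a Zimmerman–Traxler transition state gives the anti adduct, with the ynal approaching C8 trans to the larger C12 oct-2-ynyl chain (cis to the siloxy group), which sets C8 (R) and C7 (R at the diyne stage); the aldolate is acetylated in the flask and the tertiary TMS ether is then removed by mild acid methanolysis, the minor syn epimer being separated.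

**Step 8**
Reactants: 21 methyl (7R)-7-acetoxy-7-[(1R,5S)-3-chloro-5-hydroxy-5-(oct-2-yn-1-yl)-2-oxocyclopent-3-en-1-yl]hept-5-ynoate
Product: 22 punaglandin 8, methyl (5Z,7S)-7-acetoxy-7-[(1R,5S)-3-chloro-5-hydroxy-5-[(2Z)-oct-2-en-1-yl]-2-oxocyclopent-3-en-1-yl]hept-5-enoate
Conditions: H2 (1 atm), Lindlar catalyst (Pd/CaCO3, Pb-poisoned), quinoline, EtOAc, 20 °C, stopped after 2.0 equiv H2
Reagents that add atoms: none
Why: Lindlar semi-hydrogenation adds H2 syn to both internal alkynes to give the two Z-alkenes and leaves the α-chloro enone, the acetate and the three stereocentres intact (C7 changes from R to S only through the CIP priority change).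

**Compound list**
1 | (R)-4-hydroxycyclopent-2-en-1-one | O=C1C=C[C@H](O)C1 | starting material
2 | 3-bromoprop-1-yne | C#CCBr | starting material
3 | (R)-4-[(trimethylsilyl)oxy]cyclopent-2-en-1-one | O=C1C=C[C@H](O[Si](C)(C)C)C1 | intermediate
4 | chlorobis(cyclopentadienyl)(propa-1,2-dien-1-yl)titanium | C=C=C[Ti](Cl)(C1C=CC=C1)C1C=CC=C1 | intermediate
5 | chlorobis(cyclopentadienyl)titanium (1S,4R)-1-(prop-2-yn-1-yl)-4-[(trimethylsilyl)oxy]cyclopent-2-en-1-olate | C#CC[C@@]1(O[Ti](Cl)(C2C=CC=C2)C2C=CC=C2)C=C[C@H](O[Si](C)(C)C)C1 | intermediate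
6 | (1S,4R)-1-(prop-2-yn-1-yl)-1,4-bis[(trimethylsilyl)oxy]cyclopent-2-ene | C#CC[C@@]1(O[Si](C)(C)C)C=C[C@H](O[Si](C)(C)C)C1 | intermediate
7 | 1-iodopentane | CCCCCI | starting material
8 | lithium acetylide of 6 | [Li]C#CC[C@@]1(O[Si](C)(C)C)C=C[C@H](O[Si](C)(C)C)C1 | intermediate
9 | (1S,4R)-1-(oct-2-yn-1-yl)-1,4-bis[(trimethylsilyl)oxy]cyclopent-2-ene | CCCCCC#CC[C@@]1(O[Si](C)(C)C)C=C[C@H](O[Si](C)(C)C)C1 | intermediate
10 | (1R,4S)-4-(oct-2-yn-1-yl)-4-[(trimethylsilyl)oxy]cyclopent-2-en-1-ol | CCCCCC#CC[C@@]1(O[Si](C)(C)C)C=C[C@H](O)C1 | intermediate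
11 | (S)-4-(oct-2-yn-1-yl)-4-[(trimethylsilyl)oxy]cyclopent-2-en-1-one | CCCCCC#CC[C@@]1(O[Si](C)(C)C)C=CC(=O)C1 | intermediate
12 | (4S)-2,3-dichloro-4-(oct-2-yn-1-yl)-4-[(trimethylsilyl)oxy]cyclopentan-1-one | CCCCCC#CC[C@@]1(O[Si](C)(C)C)C(Cl)C(Cl)C(=O)C1 | intermediate
13 | (S)-2-chloro-4-(oct-2-yn-1-yl)-4-[(trimethylsilyl)oxy]cyclopent-2-en-1-one | CCCCCC#CC[C@@]1(O[Si](C)(C)C)C=C(Cl)C(=O)C1 | intermediate
14 | hex-5-ynoic acid | C#CCCCC(=O)O | starting material
15 | lithium 6-lithiohex-5-ynoate | [Li]C#CCCCC(=O)O[Li] | intermediate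
16 | 7-oxohept-5-ynoic acid | O=CC#CCCCC(=O)O | intermediate
17 | methyl 7-oxohept-5-ynoate | COC(=O)CCCC#CC=O | intermediate
18 | lithium dienolate of 13 | CCCCCC#CC[C@@]1(O[Si](C)(C)C)C=C(Cl)C(O[Li])=C1 | intermediate
19 | lithium (7R)-aldolate of 13 and 17 | CCCCCC#CC[C@@]1(O[Si](C)(C)C)C=C(Cl)C(=O)[C@@H]1[C@H](C#CCCCC(=O)OC)O[Li] | intermediate
20 | methyl (7R)-7-acetoxy-7-[(1R,5S)-3-chloro-5-(oct-2-yn-1-yl)-2-oxo-5-[(trimethylsilyl)oxy]cyclopent-3-en-1-yl]hept-5-ynoate | CCCCCC#CC[C@@]1(O[Si](C)(C)C)C=C(Cl)C(=O)[C@@H]1[C@H](C#CCCCC(=O)OC)OC(C)=O | intermediate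
21 | methyl (7R)-7-acetoxy-7-[(1R,5S)-3-chloro-5-hydroxy-5-(oct-2-yn-1-yl)-2-oxocyclopent-3-en-1-yl]hept-5-ynoate | CCCCCC#CC[C@@]1(O)C=C(Cl)C(=O)[C@@H]1[C@H](C#CCCCC(=O)OC)OC(C)=O | intermediate
22 | punaglandin 8, methyl (5Z,7S)-7-acetoxy-7-[(1R,5S)-3-chloro-5-hydroxy-5-[(2Z)-oct-2-en-1-yl]-2-oxocyclopent-3-en-1-yl]hept-5-enoate | CCCCC/C=C\C[C@@]1(O)C=C(Cl)C(=O)[C@@H]1[C@H](/C=C\CCCC(=O)OC)OC(C)=O | target

**Step count**
Total: 8 steps. Longest linear sequence: 6 steps (1, 2, 3, 4, 7, 8).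

**Three steps most likely to fail, each with a fallback**

Step 1 (facial selectivity of the propargyl transfer, and tolerance of the 4-siloxy enone to Ti(III)/Mn). The fallback sets out from 1 and comes back at 9. Compound 1 is silylated (TMSCl, imidazole) and 3 is isolated. Oct-2-yne is lithiated at C1 (t-BuLi, THF) to 1-lithiooct-2-yne F1 and transmetalated with ClTi(OiPr)3 to (octa-1,2-dien-3-yl)tri(propan-2-yloxy)titanium F2. F2 adds to 3 by a polar SE2′ path anti to the siloxy group and gives the titanium alkoxide of the octynyl adduct F3, which is silylated in the flask (TMSOTf, 2,6-lutidine) to 9. Compound 9 re-enters at the methanolysis of step 2, so the radical propargylation and the alkylation are both replaced by one polar addition of the complete C8 chain.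

Step 4 (competing chlorination of the alkyne, or loss of the TMS ether). The fallback sets out from 11 and comes back at 13. Nucleophilic epoxidation (TBHP, DBU, CH2Cl2, 0 °C), which cannot touch the alkyne, gives (4S)-2,3-epoxy-4-(oct-2-yn-1-yl)-4-[(trimethylsilyl)oxy]cyclopentan-1-one F4. HCl in Et2O opens it at C10 to (4S)-2-chloro-3-hydroxy-4-(oct-2-yn-1-yl)-4-[(trimethylsilyl)oxy]cyclopentan-1-one F5, which dehydrates and loses the silyl group to give (S)-2-chloro-4-hydroxy-4-(oct-2-yn-1-yl)cyclopent-2-en-1-one F6. N-(Trimethylsilyl)imidazole then returns 13.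

Step 7 (low anti:syn ratio at C7, or elimination of the β-acetoxy ketone). The fallback sets out from 13 (with 17) and comes back at 20. Soft enolisation with Cy2BCl/Et3N (Et2O, 0 °C) gives the dicyclohexylboron dienolate of 13 F7. Its closed boron aldol with 17 at −78 °C gives the dicyclohexylboron aldolate F8 with higher anti selectivity, and a non-oxidative methanol work-up frees methyl (7R)-7-[(1R,5S)-3-chloro-5-(oct-2-yn-1-yl)-2-oxo-5-[(trimethylsilyl)oxy]cyclopent-3-en-1-yl]-7-hydroxyhept-5-ynoate F9. Separate acetylation (Ac2O, pyridine, cat. DMAP, 0 °C) gives 20, which is desilylated to 21 as in step 7.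

**Further compounds**
F1 | step 1 | 1-lithiooct-2-yne | [Li]CC#CCCCCC
F2 | step 1 | (octa-1,2-dien-3-yl)tri(propan-2-yloxy)titanium | C=C=C(CCCCC)[Ti](OC(C)C)(OC(C)C)OC(C)C
F3 | step 1 | tri(propan-2-yloxy)titanium (1S,4R)-1-(oct-2-yn-1-yl)-4-[(trimethylsilyl)oxy]cyclopent-2-en-1-olate | CCCCCC#CC[C@@]1(O[Ti](OC(C)C)(OC(C)C)OC(C)C)C=C[C@H](O[Si](C)(C)C)C1
F4 | step 4 | (4S)-2,3-epoxy-4-(oct-2-yn-1-yl)-4-[(trimethylsilyl)oxy]cyclopentan-1-one | CCCCCC#CC[C@@]1(O[Si](C)(C)C)C2OC2C(=O)C1
F5 | step 4 | (4S)-2-chloro-3-hydroxy-4-(oct-2-yn-1-yl)-4-[(trimethylsilyl)oxy]cyclopentan-1-one | CCCCCC#CC[C@@]1(O[Si](C)(C)C)C(O)C(Cl)C(=O)C1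
F6 | step 4 | (S)-2-chloro-4-hydroxy-4-(oct-2-yn-1-yl)cyclopent-2-en-1-one | CCCCCC#CC[C@@]1(O)C=C(Cl)C(=O)C1
F7 | step 7 | dicyclohexylboron dienolate of 13 | CCCCCC#CC[C@@]1(O[Si](C)(C)C)C=C(Cl)C(OB(C2CCCCC2)C2CCCCC2)=C1
F8 | step 7 | dicyclohexylboron (7R)-aldolate of 13 and 17 | CCCCCC#CC[C@@]1(O[Si](C)(C)C)C=C(Cl)C(=O)[C@@H]1[C@H](C#CCCCC(=O)OC)OB(C1CCCCC1)C1CCCCC1
F9 | step 7 | methyl (7R)-7-[(1R,5S)-3-chloro-5-(oct-2-yn-1-yl)-2-oxo-5-[(trimethylsilyl)oxy]cyclopent-3-en-1-yl]-7-hydroxyhept-5-ynoate | CCCCCC#CC[C@@]1(O[Si](C)(C)C)C=C(Cl)C(=O)[C@@H]1[C@H](C#CCCCC(=O)OC)O
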